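Over 15 h we need two things for ochre and red: where the curve of reacted electrophile bends, and what it gains afterwards.

| flask | electrophile | free base | protonated nucleophile | remark | time |
|---|---|---|---|---|---|
| south-west | 0.050 M | 1.3 equiv | 1.5 equiv | run made earlier |  |
| east | 0.050 M | 2.2 equiv | 1.5 equiv | run made earlier |  |
| ochre | 0.050 M | 1.10 equiv | 1.50 equiv |  | 15 h |
| red | 0.050 M | 1.40 equiv | 1.50 equiv |  | 15 h |

| run | time / h | electrophile / % | target / % |
|---|---|---|---|
| south-west | 1.33 | 73 | 30 |
| south-west | 4.00 | 52 | 50 |
| south-west | 8.00 | 36 | 63 |
| south-west | 10.0 | 32 | 66 |
| south-west | 15.0 | 30 | 69 |
| east | 1.33 | 62 | 36 |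
| east | 2.50 | 43 | 55 |
| east | 4.00 | 29 | 65 |
| east | 8.00 | 16 | 80 |
| east | 15.0 | 10 | 85 |

(standard deviation of a reading: 2 percentage points)

- a reading or a percentage of target counts all its forms, free or not

1. part of the electrophile that has reacted at the end, ochre
2. part of the electrophile that has reacted at the end, red
3. what raising the equivalents of free base from its lowest to its highest value here does to the part of the electrophile that has reacted (changes below 5 percentage points count as none) (no change / it rises / it falls)

The south-west run starts steeply, with 27.0% reacted at 1.33 h. Its electrophile reading loses 16 percentage points between 4.00 h and 8.00 h but 6 points between 8.00 h and 15.0 h, a longer stretch, so we place a rough knee near 8.00 h. There 64.0% had reacted on 1.3 equiv of free base. That gives 2.03 per electrophile reacted, our base cost, the free base charged divided by the fraction reacted at the knee. We read it as two duties: freeing the nucleophile from the protonated nucleophile, then taking up the acid released.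

The east run's charge covers 108% of the electrophile, and it reads 90.0% reacted at 15.0 h. Its first reading gives 1.41 times the south-west reaction for 1.69 times the base. Start slope and final reading thus both grow with the charge, roughly, and we keep the knee near 8.00 h in ochre and red.

Ochre's knee stands at 54.2%, red's at 68.9%. After its knee the south-west run gained 6 points, from 36% of electrophile, each reading scattering by 2 points. Scaling that tail to the electrophile left at each knee, we expect 61.8% for ochre and 74.1% for red, a rise of 12 points.

The forecast, holding that “free base is being used up”, puts ochre at 59%, lower than ours, and red at 73%, and for the trend says it rises.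

    electrophile + nucleophile → acid set free + target (k = 5.50 /M/h)
    nucleophile + acid set free ⇌ protonated nucleophile, settled at all times (K = 570 /M)
    acid set free + free base ⇌ salt of the base, settled at all times (K = 65000 /M)
    2 electrophile → self-condensation product (k = 0.0780 /M/h)
    free base ⇌ dormant form (K = 9.90, k = 0.160 /h)
    crystals ⇌ target, rate k6*(cs6 - [target]) while solid is left; crystals form when [target] > cs6 (solubility = 3.50 mM, k = 1.40 /h)

The flask gives 67.2% for ochre and 75.2% for red; with more base it rises, by 8.1 points. Red lies 1.1 points above our figure, ochre 5.4 points. Ochre stands 13 points past its knee, with 0.11% of its free base, the limiting reagent, left. The same flask as red with 5.60 equiv of free base has a cover of 276%. At 15.0 h it has reacted 95.4%, which at our cost is 1.94 of base, and 4.6% of its electrophile is left.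

The earlier runs and the new flask are simulated for substances that don't exist.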